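## The problem

The target, compound 25, is epigallocatechin-(4β→8)-epigallocatechin 3-O-gallate-(4β→8)-epigallocatechin: three 2-(3,4,5-trihydroxyphenyl)chroman-3-ol units joined head to tail by two diarylmethine bonds, each from C4 of one unit to C8 of ring A of the next, with a galloyl ester on the C3 oxygen of the middle unit. There are eight stereocentres (C2 and C3 of the terminal unit; C2, C3 and C4 of the middle and of the upper unit); every unit is 2,3-cis and both interflavan bonds are trans to the neighbouring C3 oxygen. Within one unit the C3 oxygen substituent can steer a bond formed at C4 to the opposite face, but no unit controls C2 or C3 of another, so these centres must be bought or set unit by unit. The eighteen phenols (twelve of them in four pyrogallol rings) oxidise in air and base, the gallate is lost to strong base or nucleophiles, the C4–C8 bonds cleave under protic acid, and the benzylic C2–O1 ether can epimerise by ring opening, so the phenols must stay masked until a neutral last step. The two lower units map onto commercial (−)-epigallocatechin 1 and the galloyl group onto the commercial acid 3, so the real task is to attach a fully substituted third unit at the crowded C8 of the gallate-bearing unit with control of three new stereocentres. The enabling feature lies in the upper unit: C2 carries ring B and an oxygen, C3 an oxygen, and C4 two aryl groups (ring A of the upper unit and C8 of the middle unit). With O1–C2 opened, C2 is an α-oxybenzyl group that can sit on boron, C3–C4 is the alkene of an alkenylboron ate complex, and C8 is an aryl electrophile, so C2–C3 and C4–C8 can be formed in one three-component 1,2-metallate coupling.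

## Retrosynthesis

**25 from 24.** Only O–benzyl bonds are cut. All eighteen phenols and the terminal 3-OH are carried as benzyl ethers in 24. Benzyl survives organolithium, palladium, fluoride and peroxide steps and leaves under neutral hydrogenolysis, which methyl ethers, acetates or silyl ethers would not allow together. The forward step must remove nineteen benzyl groups without touching the gallate or the benzylic C2–O1 and C4–aryl bonds.

**24 from 23.** The O1–C2 bond of the upper unit is cut. Cutting O1–C8a instead would need an aryl C–O bond formation on a halogenated ring A. Cutting C4–C8 alone is the classical cation coupling, which is kept as the fallback. Opening O1–C2 turns the upper unit into an acyclic chain (phenol, anti-1,2-diol, diarylmethine) in 23, on which the three-component coupling can act. The forward step is an intramolecular SN2 etherification with inversion at benzylic C2, so C2 in 23 has the configuration opposite to that in 24.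

**23 from 19 through 20 and 22.** No skeletal bond is cut. The C2 hydroxyl is traced to a tert-butyldimethylsilyl ether, the ring A phenol to a methoxymethyl ether, and the C3 hydroxyl to a C–B bond. Each group is released by a reagent that is neither a protic acid nor a strong base (perborate, silyl triflate with bipyridyl, fluoride). The benzylic C2 hydroxyl is set free last, and C–B oxidation must proceed with retention so that C3 is fixed in the C–C bond-forming step.

**19 from 8, 12 and 16 (through 17 and 18).** C4–C8 and C2–C3 are cut together. A single C4–C8 cut needs a complete upper flavan unit as a cation donor. A single C2–C3 cut would be an aldol-type union with no handle for C4. The double cut divides the upper unit into a one-carbon piece with one stereocentre (boronate 12), an achiral two-carbon alkene piece (iodide 16, used as alkenyllithium 17), and bromide 8, which already holds five of the eight stereocentres. The forward reaction must add the migrating group and the aryl group anti across the E alkene, keep the configuration of the migrating carbon, select one alkene face, and let the 1,2-shift outrun direct alkenyl transfer to palladium.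

**8 from 6 and 7.** The C4(middle)–C8(terminal) bond is cut. The galloyl ester is already in place in donor 6, so no late selective acylation is needed, and as a neighbouring group it steers the nucleophile to the β face. The bromine at C8 of donor 6 blocks self-condensation and later serves as the handle for step 12. The forward step is a cation coupling at C8 of 7, trans to the C3 ester.

**6 and 7 from 2 and 3; 2 from 1.** Donor 6 is traced through bromide 5 (C4 oxidation, C8 bromination) to ester 4, which is cut at the ester C–O bond into alcohol 2 and acid 3. Acceptor 7 is the 3-O-benzyl ether of the same alcohol 2, and 2 is the pentabenzyl ether of 1. The ester bond is made on the protected alcohol rather than carried through an eightfold phenol alkylation of a preformed polyphenol ester, in which C-benzylation of ring A and loss of the acyl group would compete. One benzylation of 1 thus feeds both lower units.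

**12 from 9 through 10 and 11.** The benzylic C–B bond is cut, which leads to aldehyde 10 and a boryl-copper addition to C=O, followed by O-silylation. This step sets the carbon that becomes C2, with the configuration that the later inversion requires.

**16 from 13 through 14 and 15.** The C=C bond is cut to aldehyde 15 (one-carbon iodo-olefination). Two phenols are benzylated; the third, which becomes O1, carries the small methoxymethyl group, which is stable to tert-butyllithium and removable without acid.

## Roads not taken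

Alternative 1: The cut is C2=C3 of the terminal unit. The aldehyde ester A1 (a 3-O-silyl benzylated middle unit whose C4 aryl group carries an arylacetaldehyde side chain and an aryl 3,4,5-tribenzyloxybenzoate) would be treated with low-valent titanium from TiCl3 and zinc–copper couple. Reductive coupling of the aldehyde carbon with the ester carbonyl carbon would close ring C as the 2-aryl-4H-chromene A2.
- Merits: the key step belongs to an established class of reductive oxo-ester cyclisations and needs no chiral catalyst, so it is closer to known chemistry than step 12.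
- Weak points: it rebuilds the one unit whose stereocentres come free with 1. After A2, C2 and C3 must be created by hydroboration; syn addition places the new C3 oxygen trans to ring B (the target is cis), and the only control of the face is a stereocentre on the neighbouring unit. Titanium chlorides are Lewis acids next to an acid-labile interflavan bond. The gallate and the whole upper unit remain to be added.
- Comparison: against the better precedent of this key step, the chosen plan has every stereocentre either bought or set by a stereospecific event, fewer steps after the key step, and a classical fallback.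

Alternative 2: The cut runs through ring A of the middle unit (C8a–C8, C6–C7, and C4a–C8a re-formed). Heating the 4-substituted 3-benzyloxycyclobutenone A3 with the upper-unit siloxyalkyne A4 would give a vinylketene, [2+2] addition, 4π opening, 6π closure and tautomerisation (Danheiser benzannulation), ending in the trimer A5 with ring C of the middle unit still open.
- Merits: ring A is born fully substituted, so the crowded C8–C4 bond is never formed at a hindered arene, the substitution pattern follows from the mechanism, and no metal is used. In this respect it is better than the chosen plan, which must force palladium into a doubly ortho-substituted, electron-rich C–Br bond.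
- Weak points: both partners are late-stage compounds. A3 must carry the open C2–C3–C4 triad of the middle unit, three stereocentres made without a ring, together with the terminal unit and the gallate, on a heat- and base-sensitive cyclobutenone. A4 needs a flavan alkynylated at C4 on the β face. The cascade runs hot beside a β-acyloxy group. After A5 a ring closure and the separation of three kinds of oxygen protection remain.
- Comparison: the C2 and C3 stereocentres that 1 supplies to the middle unit are discarded and rebuilt. The chosen plan sets against the hindered oxidative addition a much shorter route that keeps both catechin-derived units intact.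

Alternative 3: The cut is C2=C3 of the middle unit. The aryl ester A6, with a vinyl group on the C4 stereocentre, would be methylenated with Cp2TiCH2ClAlMe2, and the enol ether would undergo ring-closing metathesis with the vinyl group (excess of the same reagent or second-generation Grubbs catalyst) to give the 4H-chromene A7.
- Merits: ester methylenation and enol ether metathesis are both known on aryl esters, the terminal unit comes from 1, and the key step is better precedented than step 12.
- Weak points: the diaryl(vinyl)methine stereocentre of A6 needs its own asymmetric synthesis. Syn hydroboration of A7 anti to the C4 aryl group would give the 3,4-trans relationship but would put ring B cis to that aryl group, whereas the target has it trans (2,3-cis); changing C3 afterwards does not repair C2. The titanium reagent attacks every ester, so the gallate must come later, and the upper unit is still missing.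
- Comparison: the precedent is better, but the stereochemical outcome does not match the epi series. The chosen plan keeps C2 and C3 of the middle unit from 1 and sets C4 in a neighbouring-group-controlled coupling.

Key step: step 12

Assumption: the ligand antipode named in step 12, (Sp,Sp)-MandyPhos, is taken to give the configurations drawn; if the sense of induction is the opposite, the mirror-image ligand is used and nothing else changes. Step 8 is written for the DTBM-SEGPHOS antipode that delivers the R boronate.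

## Route

Step 1
Reactants: 1 (−)-epigallocatechin
Product: 2 5,7,3′,4′,5′-penta-O-benzyl-(−)-epigallocatechin
Conditions: BnBr, K2CO3, DMF, 0 °C → rt
Reagents that add atoms: benzyl bromide, BrCc1ccccc1
Why: Williamson etherification of the five phenols; carbonate does not deprotonate the secondary 3-OH, which stays free, and C2 and C3 are not touched.

Step 2
Reactants: 2 5,7,3′,4′,5′-penta-O-benzyl-(−)-epigallocatechin; 3 3,4,5-tris(benzyloxy)benzoic acid
Product: 4 octa-O-benzyl-(−)-epigallocatechin gallate
Conditions: 3 (1.5 equiv), DCC, DMAP, CH2Cl2, 0 °C → rt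
Reagents that add atoms: none
Why: Steglich esterification: DCC activates acid 3 as the O-acylisourea and DMAP relays the acyl group to the 3-OH, the only free hydroxyl of 2; no stereocentre is involved.

Step 3
Reactants: 4 octa-O-benzyl-(−)-epigallocatechin gallate
Product: 5 8-bromo-octa-O-benzyl-(−)-epigallocatechin gallate
Conditions: NBS, CH2Cl2, −20 °C → 0 °C
Reagents that add atoms: N-bromosuccinimide, O=C1CCC(=O)N1Br
Why: Electrophilic aromatic bromination; ring A is a phloroglucinol triether and far more electron-rich than ring B or the ester-deactivated galloyl ring, and in 5,7-dibenzyloxyflavans C8 reacts before C6.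

Step 4
Reactants: 5 8-bromo-octa-O-benzyl-(−)-epigallocatechin gallate
Product: 6 8-bromo-4β-(2-ethoxyethoxy)-octa-O-benzyl-epigallocatechin gallate
Conditions: DDQ, 2-ethoxyethanol, CH2Cl2, rt
Reagents that add atoms: 2-ethoxyethanol, CCOCCO
Why: DDQ benzylic oxidation: hydride loss from C4 gives a cation stabilised by the ring A oxygens, which the alcohol captures trans to the C3 ester; benzyl ethers, bromide and ester are inert.

Step 5
Reactants: 2 5,7,3′,4′,5′-penta-O-benzyl-(−)-epigallocatechin
Product: 7 3,5,7,3′,4′,5′-hexa-O-benzyl-(−)-epigallocatechin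
Conditions: NaH, BnBr, n-Bu4NI (cat.), THF/DMF, 0 °C → rt
Reagents that add atoms: benzyl bromide, BrCc1ccccc1
Why: Williamson etherification of the secondary alkoxide; with all phenols capped there is no path to ring opening at C2.

Step 6
Reactants: 6 8-bromo-4β-(2-ethoxyethoxy)-octa-O-benzyl-epigallocatechin gallate; 7 3,5,7,3′,4′,5′-hexa-O-benzyl-(−)-epigallocatechin
Product: 8 tetradeca-O-benzyl 8-bromo-epigallocatechin 3-O-gallate-(4β→8)-epigallocatechin
Conditions: TMSOTf (cat.), 7 (1.5 equiv), CH2Cl2, −78 °C → −40 °C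
Reagents that add atoms: none
Why: Lewis-acid-promoted Friedel–Crafts-type coupling of a flavan-4-yl cation: the C3 galloyl carbonyl bridges the α face of the cation, so C8 of 7, its most nucleophilic position, attacks from the β face and sets C4 trans to the C3 oxygen; the bromine at C8 of 6 prevents self-condensation.

Step 7
Reactants: 9 3,4,5-trihydroxybenzaldehyde
Product: 10 3,4,5-tris(benzyloxy)benzaldehyde
Conditions: BnBr, K2CO3, DMF, 60 °C
Reagents that add atoms: benzyl bromide, BrCc1ccccc1
Why: Williamson etherification of the three phenols; the aldehyde is inert to carbonate.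

Step 8
Reactants: 10 3,4,5-tris(benzyloxy)benzaldehyde
Product: 12 (R)-(tert-butyldimethylsilyloxy)[3,4,5-tris(benzyloxy)phenyl]methyl pinacol boronate, via α-hydroxy boronate 11 (not isolated)
Conditions: B2pin2, CuCl (5 mol%), DTBM-SEGPHOS (5 mol%, whichever enantiomer gives the configuration drawn), KOt-Bu (10 mol%), MeOH, THF, 0 °C; then TBSCl, imidazole, 0 °C → rt
Reagents that add atoms: bis(pinacolato)diboron, CC1(C)OB(OC1(C)C)B1OC(C)(C)C(C)(C)O1; tert-butyldimethylsilyl chloride, CC(C)(C)[Si](C)(C)Cl
Why: Proposed new method: a boryl-copper species formed from CuCl, KOt-Bu, the bisphosphine and B2pin2 adds across the aldehyde C=O on the face left open by the ligand, methanol protonates the copper alkoxide to 11 before boron can shift from carbon to oxygen, and silylation in the same flask blocks that shift; the closest known reaction type is the enantioselective monovalent-copper-catalysed borylation of aliphatic aldehydes with O-protection in the same flask, while aryl aldehydes are established substrates only for the racemic copper-catalysed borylation, so sense and level of induction at this benzylic carbon (the later C2) are untested.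

Step 9
Reactants: 13 2,4,6-trihydroxybenzaldehyde
Product: 14 2,4-bis(benzyloxy)-6-hydroxybenzaldehyde
Conditions: BnBr (2 equiv), K2CO3, DMF, rt
Reagents that add atoms: benzyl bromide, BrCc1ccccc1
Why: Williamson etherification that stops after two alkylations, because the last ortho hydroxyl is held in a hydrogen bond to the aldehyde and is the least acidic and least nucleophilic.

Step 10
Reactants: 14 2,4-bis(benzyloxy)-6-hydroxybenzaldehyde
Product: 15 2,4-bis(benzyloxy)-6-(methoxymethoxy)benzaldehyde
Conditions: MOMCl, i-Pr2NEt, CH2Cl2, 0 °C → 40 °C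
Reagents that add atoms: chloromethyl methyl ether, COCCl
Why: O-alkylation of the phenol with a reactive α-chloro ether (acetal formation), which overcomes the hydrogen bond that stopped benzylation.

Step 11
Reactants: 15 2,4-bis(benzyloxy)-6-(methoxymethoxy)benzaldehyde
Product: 16 (E)-1,5-bis(benzyloxy)-2-(2-iodoethenyl)-3-(methoxymethoxy)benzene
Conditions: CrCl2 (6 equiv), CHI3 (2 equiv), THF, 0 °C → rt
Reagents that add atoms: iodoform, IC(I)I
Why: Takai olefination: the geminal dichromium species from iodoform adds to the aldehyde and eliminates to the E alkenyl iodide; aryl aldehydes are good substrates and the ethers are inert.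

Step 12
Reactants: 16 (E)-1,5-bis(benzyloxy)-2-(2-iodoethenyl)-3-(methoxymethoxy)benzene; 12 (R)-(tert-butyldimethylsilyloxy)[3,4,5-tris(benzyloxy)phenyl]methyl pinacol boronate; 8 tetradeca-O-benzyl 8-bromo-epigallocatechin 3-O-gallate-(4β→8)-epigallocatechin
Product: 19 dimer carrying at C8 of the gallate-bearing unit the open-chain upper unit (C3–Bpin; C2–OTBS; ring A methoxymethyl ether), via alkenyllithium 17 (not isolated), via boron ate complex 18 (not isolated)
Conditions: t-BuLi (2 equiv), Et2O, −78 °C; 12, THF, −78 °C → rt; then 8, Pd(OAc)2 (5 mol%), (Sp,Sp)-MandyPhos (6 mol%), NaOTf, THF, 60 °C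
Reagents that add atoms: none
Why: Proposed new method: iodine–lithium exchange gives the E alkenyllithium 17 with retention, which adds to boron of 12 to give ate complex 18; zerovalent palladium formed from Pd(OAc)2 and MandyPhos inserts into the C8–Br bond of 8, NaOTf removes halide, and the cationic arylpalladium binds the alkene of 18. The α-silyloxybenzyl group then shifts from boron to the boron-bearing alkene carbon anti to palladium, with retention at the migrating carbon, while palladium bonds to the benzylic carbon, and reductive elimination joins that carbon to C8 with retention. The closest known reaction type is the palladium-catalysed conjunctive cross-coupling of alkenylboron ate complexes with aryl triflates and halides, which has not been shown with an α-oxybenzyl migrating group or with a doubly ortho-substituted, electron-rich aryl bromide. No ring closes in this step. C3 and C4 arise as a pair: their relative configuration follows from anti addition across the E alkene (later the 3,4-trans relationship), their absolute sense from the alkene face chosen by the palladium–MandyPhos cation, with the ligand antipode matched to the R boronate, and C2 is carried over unchanged from 12. The step needs the 1,2-shift to outrun direct alkenyl transfer to palladium (a Suzuki-type path) and β-hydride loss; the electron-rich ring A on the alkene favours benzylic Pd–C bonding, crowding at boron and at the arylpalladium disfavours the B–O–Pd bridged transfer, and the wide-bite bisphosphine speeds reductive elimination. The ester of 8 never meets an organolithium, because 17 is consumed by 12 before 8 is added.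

Step 13
Reactants: 19 dimer carrying the open-chain upper unit with C3–Bpin
Product: 20 C3 alcohol of 19 (C3–OH in place of C3–Bpin)
Conditions: NaBO3·4H2O, THF/H2O, rt
Reagents that add atoms: sodium perborate tetrahydrate, [Na+].O[B-]1(O)OO1.O.O.O
Why: Oxidation of a secondary alkylboronate: peroxide adds to boron and C3 migrates from boron to oxygen with retention; the weakly basic medium spares the gallate, the silyl ether and the methoxymethyl ether.

Step 14
Reactants: 20 C3 alcohol of 19
Product: 22 ring A phenol (methoxymethyl group removed; C2–OTBS and C3–OH retained), via bis(trimethylsilyl) ether 21 (not isolated)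
Conditions: TMSOTf, 2,2′-bipyridyl, CH2Cl2, 0 °C → rt; then H2O
Reagents that add atoms: none
Why: Non-acidic cleavage of an aryl methoxymethyl ether: the silyl triflate–bipyridyl pair moves a trimethylsilyl group onto the phenol oxygen and the methoxymethyl group onto a pyridine nitrogen, and water then hydrolyses the aryl and C3 trimethylsilyl ethers; no free acid reaches the TBS ether, the benzyl ethers or the interflavan bond.

Step 15
Reactants: 22 ring A phenol with C2–OTBS
Product: 23 triol (ring A phenol, C2–OH, C3–OH)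
Conditions: TBAF, AcOH, THF, 0 °C → rt
Reagents that add atoms: none
Why: Fluoride-induced cleavage of the silyl ether; buffering with acetic acid keeps phenoxide and alkoxide concentrations low, so the gallate is not attacked.

Step 16
Reactants: 23 triol
Product: 24 nonadeca-O-benzyl epigallocatechin-(4β→8)-epigallocatechin 3-O-gallate-(4β→8)-epigallocatechin with free 3-OH in the upper unit
Conditions: PPh3, DIAD, THF, 0 °C → rt
Reagents that add atoms: none
Why: Intramolecular Mitsunobu etherification: the benzylic C2 hydroxyl becomes the oxyphosphonium leaving group and the ring A phenoxide displaces it in a 6-exo-tet SN2 step, so O1–C2 forms with inversion and the anti 2,3-diol becomes the 2,3-cis flavan-3-ol; closure with a free 3-OH is known in flavan-3-ol synthesis, and the two meta benzyloxy groups of ring B hold back ionisation at C2.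

Step 17
Reactants: 24 nonadeca-O-benzyl trimer
Product: 25 epigallocatechin-(4β→8)-epigallocatechin 3-O-gallate-(4β→8)-epigallocatechin (target)
Conditions: H2 (1 atm), Pd(OH)2/C, THF/MeOH/H2O, rt
Reagents that add atoms: none
Why: Catalytic hydrogenolysis of nineteen benzyl ethers under neutral conditions; the gallate, the interflavan bonds and all stereocentres are unaffected.

## Compound list

1 | (−)-epigallocatechin, (2R,3R) | O[C@@H]1Cc2c(O)cc(O)cc2O[C@@H]1c1cc(O)c(O)c(O)c1 | starting material

2 | 5,7,3′,4′,5′-penta-O-benzyl-(−)-epigallocatechin, (2R,3R), 3-OH free | O[C@@H]1Cc2c(OCc9ccccc9)cc(OCc9ccccc9)cc2O[C@@H]1c7cc(OCc9ccccc9)c(OCc9ccccc9)c(OCc9ccccc9)c7 | intermediate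

3 | 3,4,5-tris(benzyloxy)benzoic acid | OC(=O)c1cc(OCc2ccccc2)c(OCc2ccccc2)c(OCc2ccccc2)c1 | starting material

4 | octa-O-benzyl-(−)-epigallocatechin gallate, (2R,3R) | O=C(O[C@@H]1Cc2c(OCc9ccccc9)cc(OCc9ccccc9)cc2O[C@@H]1c7cc(OCc9ccccc9)c(OCc9ccccc9)c(OCc9ccccc9)c7)c7cc(OCc9ccccc9)c(OCc9ccccc9)c(OCc9ccccc9)c7 | intermediate

5 | 8-bromo-octa-O-benzyl-(−)-epigallocatechin gallate, (2R,3R), bromine at C8 of ring A | O=C(O[C@@H]1Cc2c(OCc9ccccc9)cc(OCc9ccccc9)c(Br)c2O[C@@H]1c7cc(OCc9ccccc9)c(OCc9ccccc9)c(OCc9ccccc9)c7)c7cc(OCc9ccccc9)c(OCc9ccccc9)c(OCc9ccccc9)c7 | intermediate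

6 | 8-bromo-4β-(2-ethoxyethoxy)-octa-O-benzyl-epigallocatechin gallate, (2R,3R,4S), 4-alkoxy trans to the 3-ester | O=C(O[C@@H]1[C@@H](OCCOCC)c2c(OCc9ccccc9)cc(OCc9ccccc9)c(Br)c2O[C@@H]1c7cc(OCc9ccccc9)c(OCc9ccccc9)c(OCc9ccccc9)c7)c7cc(OCc9ccccc9)c(OCc9ccccc9)c(OCc9ccccc9)c7 | intermediate

7 | 3,5,7,3′,4′,5′-hexa-O-benzyl-(−)-epigallocatechin, (2R,3R) | O(Cc9ccccc9)[C@@H]1Cc2c(OCc9ccccc9)cc(OCc9ccccc9)cc2O[C@@H]1c7cc(OCc9ccccc9)c(OCc9ccccc9)c(OCc9ccccc9)c7 | intermediate

8 | tetradeca-O-benzyl 8-bromo-epigallocatechin 3-O-gallate-(4β→8)-epigallocatechin (bromine at C8 of the gallate-bearing unit, terminal 3-O-benzyl, both units 2,3-cis, interflavan bond trans to the ester) | O=C(O[C@@H]1[C@@H](c2c(OCc9ccccc9)cc(OCc9ccccc9)c3c2O[C@H](c7cc(OCc9ccccc9)c(OCc9ccccc9)c(OCc9ccccc9)c7)[C@H](OCc9ccccc9)C3)c2c(OCc9ccccc9)cc(OCc9ccccc9)c(Br)c2O[C@@H]1c7cc(OCc9ccccc9)c(OCc9ccccc9)c(OCc9ccccc9)c7)c7cc(OCc9ccccc9)c(OCc9ccccc9)c(OCc9ccccc9)c7 | intermediate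

9 | 3,4,5-trihydroxybenzaldehyde | O=Cc1cc(O)c(O)c(O)c1 | starting material

10 | 3,4,5-tris(benzyloxy)benzaldehyde | O=Cc1cc(OCc9ccccc9)c(OCc9ccccc9)c(OCc9ccccc9)c1 | intermediate

11 | (R)-hydroxy[3,4,5-tris(benzyloxy)phenyl]methyl pinacol boronate | CC1(C)OB(OC1(C)C)[C@@H](O)c7cc(OCc9ccccc9)c(OCc9ccccc9)c(OCc9ccccc9)c7 | intermediate

12 | (R)-(tert-butyldimethylsilyloxy)[3,4,5-tris(benzyloxy)phenyl]methyl pinacol boronate | CC1(C)OB(OC1(C)C)[C@@H](O[Si](C)(C)C(C)(C)C)c7cc(OCc9ccccc9)c(OCc9ccccc9)c(OCc9ccccc9)c7 | intermediate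

13 | 2,4,6-trihydroxybenzaldehyde | O=Cc1c(O)cc(O)cc1O | starting material

14 | 2,4-bis(benzyloxy)-6-hydroxybenzaldehyde | O=Cc1c(O)cc(OCc9ccccc9)cc1OCc9ccccc9 | intermediate

15 | 2,4-bis(benzyloxy)-6-(methoxymethoxy)benzaldehyde | O=Cc1c(OCOC)cc(OCc9ccccc9)cc1OCc9ccccc9 | intermediate

16 | (E)-1,5-bis(benzyloxy)-2-(2-iodoethenyl)-3-(methoxymethoxy)benzene | I/C=C/c1c(OCOC)cc(OCc9ccccc9)cc1OCc9ccccc9 | intermediate

17 | (E)-2-[2,4-bis(benzyloxy)-6-(methoxymethoxy)phenyl]ethenyllithium | [Li]/C=C/c1c(OCOC)cc(OCc9ccccc9)cc1OCc9ccccc9 | intermediate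

18 | lithium ate complex of 12 with the E alkenyl group of 17 on boron (benzylic carbon R) | [Li+].CC1(C)O[B-](OC1(C)C)(/C=C/c4c(OCOC)cc(OCc9ccccc9)cc4OCc9ccccc9)[C@@H](O[Si](C)(C)C(C)(C)C)c7cc(OCc9ccccc9)c(OCc9ccccc9)c(OCc9ccccc9)c7 | intermediate

19 | 8 with bromine replaced by a (1R,2R,3R)-1-[2,4-bis(benzyloxy)-6-(methoxymethoxy)phenyl]-2-(pinacolboryl)-3-(tert-butyldimethylsilyloxy)-3-[3,4,5-tris(benzyloxy)phenyl]propyl group (C1 = later C4, C2 = later C3, C3 = later C2) | O=C(O[C@@H]1[C@@H](c2c(OCc9ccccc9)cc(OCc9ccccc9)c3c2O[C@H](c7cc(OCc9ccccc9)c(OCc9ccccc9)c(OCc9ccccc9)c7)[C@H](OCc9ccccc9)C3)c2c(OCc9ccccc9)cc(OCc9ccccc9)c([C@@H](c4c(OCc9ccccc9)cc(OCc9ccccc9)cc4OCOC)[C@@H](B5OC(C)(C)C(C)(C)O5)[C@@H](O[Si](C)(C)C(C)(C)C)c7cc(OCc9ccccc9)c(OCc9ccccc9)c(OCc9ccccc9)c7)c2O[C@@H]1c7cc(OCc9ccccc9)c(OCc9ccccc9)c(OCc9ccccc9)c7)c7cc(OCc9ccccc9)c(OCc9ccccc9)c(OCc9ccccc9)c7 | intermediate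

20 | C3 alcohol: as 19 with hydroxyl in place of boron, side chain (1R,2R,3S) | O=C(O[C@@H]1[C@@H](c2c(OCc9ccccc9)cc(OCc9ccccc9)c3c2O[C@H](c7cc(OCc9ccccc9)c(OCc9ccccc9)c(OCc9ccccc9)c7)[C@H](OCc9ccccc9)C3)c2c(OCc9ccccc9)cc(OCc9ccccc9)c([C@@H](c4c(OCc9ccccc9)cc(OCc9ccccc9)cc4OCOC)[C@@H](O)[C@@H](O[Si](C)(C)C(C)(C)C)c7cc(OCc9ccccc9)c(OCc9ccccc9)c(OCc9ccccc9)c7)c2O[C@@H]1c7cc(OCc9ccccc9)c(OCc9ccccc9)c(OCc9ccccc9)c7)c7cc(OCc9ccccc9)c(OCc9ccccc9)c(OCc9ccccc9)c7 | intermediate

21 | bis(trimethylsilyl) ether: as 20 with trimethylsilyl on the ring A oxygen (in place of methoxymethyl) and on the C3 oxygen | O=C(O[C@@H]1[C@@H](c2c(OCc9ccccc9)cc(OCc9ccccc9)c3c2O[C@H](c7cc(OCc9ccccc9)c(OCc9ccccc9)c(OCc9ccccc9)c7)[C@H](OCc9ccccc9)C3)c2c(OCc9ccccc9)cc(OCc9ccccc9)c([C@@H](c4c(OCc9ccccc9)cc(OCc9ccccc9)cc4O[Si](C)(C)C)[C@@H](O[Si](C)(C)C)[C@@H](O[Si](C)(C)C(C)(C)C)c7cc(OCc9ccccc9)c(OCc9ccccc9)c(OCc9ccccc9)c7)c2O[C@@H]1c7cc(OCc9ccccc9)c(OCc9ccccc9)c(OCc9ccccc9)c7)c7cc(OCc9ccccc9)c(OCc9ccccc9)c(OCc9ccccc9)c7 | intermediate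

22 | ring A phenol: as 20 with free phenol in place of the methoxymethyl ether, side chain (1R,2R,3S) | O=C(O[C@@H]1[C@@H](c2c(OCc9ccccc9)cc(OCc9ccccc9)c3c2O[C@H](c7cc(OCc9ccccc9)c(OCc9ccccc9)c(OCc9ccccc9)c7)[C@H](OCc9ccccc9)C3)c2c(OCc9ccccc9)cc(OCc9ccccc9)c([C@@H](c4c(OCc9ccccc9)cc(OCc9ccccc9)cc4O)[C@@H](O)[C@@H](O[Si](C)(C)C(C)(C)C)c7cc(OCc9ccccc9)c(OCc9ccccc9)c(OCc9ccccc9)c7)c2O[C@@H]1c7cc(OCc9ccccc9)c(OCc9ccccc9)c(OCc9ccccc9)c7)c7cc(OCc9ccccc9)c(OCc9ccccc9)c(OCc9ccccc9)c7 | intermediate

23 | triol: as 22 with free C2 hydroxyl (side chain (1R,2R,3S)-1-[2,4-bis(benzyloxy)-6-hydroxyphenyl]-2,3-dihydroxy-3-[3,4,5-tris(benzyloxy)phenyl]propyl, anti 2,3-diol) | O=C(O[C@@H]1[C@@H](c2c(OCc9ccccc9)cc(OCc9ccccc9)c3c2O[C@H](c7cc(OCc9ccccc9)c(OCc9ccccc9)c(OCc9ccccc9)c7)[C@H](OCc9ccccc9)C3)c2c(OCc9ccccc9)cc(OCc9ccccc9)c([C@@H](c4c(OCc9ccccc9)cc(OCc9ccccc9)cc4O)[C@@H](O)[C@@H](O)c7cc(OCc9ccccc9)c(OCc9ccccc9)c(OCc9ccccc9)c7)c2O[C@@H]1c7cc(OCc9ccccc9)c(OCc9ccccc9)c(OCc9ccccc9)c7)c7cc(OCc9ccccc9)c(OCc9ccccc9)c(OCc9ccccc9)c7 | intermediate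

24 | nonadeca-O-benzyl epigallocatechin-(4β→8)-epigallocatechin 3-O-gallate-(4β→8)-epigallocatechin, free 3-OH in the upper unit (upper unit 2R,3R,4R; all units 2,3-cis, both interflavan bonds 3,4-trans) | O=C(O[C@@H]1[C@@H](c2c(OCc9ccccc9)cc(OCc9ccccc9)c3c2O[C@H](c7cc(OCc9ccccc9)c(OCc9ccccc9)c(OCc9ccccc9)c7)[C@H](OCc9ccccc9)C3)c2c(OCc9ccccc9)cc(OCc9ccccc9)c([C@H]3c4c(OCc9ccccc9)cc(OCc9ccccc9)cc4O[C@H](c7cc(OCc9ccccc9)c(OCc9ccccc9)c(OCc9ccccc9)c7)[C@@H]3O)c2O[C@@H]1c7cc(OCc9ccccc9)c(OCc9ccccc9)c(OCc9ccccc9)c7)c7cc(OCc9ccccc9)c(OCc9ccccc9)c(OCc9ccccc9)c7 | intermediate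

25 | epigallocatechin-(4β→8)-epigallocatechin 3-O-gallate-(4β→8)-epigallocatechin (CNP0278699.1) | O=C(O[C@@H]1[C@@H](c2c(O)cc(O)c3c2O[C@H](c2cc(O)c(O)c(O)c2)[C@H](O)C3)c2c(O)cc(O)c([C@H]3c4c(O)cc(O)cc4O[C@H](c4cc(O)c(O)c(O)c4)[C@@H]3O)c2O[C@@H]1c1cc(O)c(O)c(O)c1)c1cc(O)c(O)c(O)c1 | target

## Step count and least certain steps

Total: 17 steps. Longest linear sequence: 11 steps (1 → 2 → 4 → 5 → 6 → 8 → 19 → 20 → 22 → 23 → 24 → 25; steps 1, 2, 3, 4, 6, 12, 13, 14, 15, 16, 17).

**Step 12 (key step, proposed new method).** The most likely failures are: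
- transfer of the alkenyl group from boron to palladium without the 1,2-shift, which ends in plain Suzuki-type coupling;
- no oxidative addition at the doubly ortho-substituted, electron-rich C8–Br bond;
- poor face selectivity when ligand and R boronate are mismatched;
- β-hydride loss from the benzylic palladium intermediate.

A first adjustment inside the strategy is a bulkier diol on boron. The fallback uses only known cation chemistry and sets out from 4, 2 and 7. Oxidation of 4 with DDQ and 2-ethoxyethanol gives the bromine-free 4β-(2-ethoxyethoxy)-octa-O-benzyl-epigallocatechin gallate F1. TMSOTf-promoted coupling of F1 with an excess of 7 gives the bromine-free dimer F2. Compound 2 is oxidised in the same way to 4β-(2-ethoxyethoxy)-penta-O-benzyl-epigallocatechin F3, whose free 3-OH directs attack to the opposite face. TMSOTf-promoted coupling of F3 with an excess of F2, at C8 of the gallate-bearing unit, gives 24, where the route is rejoined.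

**Step 8 (proposed new method).** The most likely failure is erosion of enantiopurity, because the benzylic copper alkoxide can pass boron from carbon to oxygen or add reversibly before protonation. The fallback sets out from 10. Borylation with B2pin2 under the achiral catalyst chloro(1,3-dicyclohexylimidazol-2-ylidene)copper, (ICy)CuCl, a known reaction of aryl aldehydes, followed by silylation, gives the racemic silyloxybenzyl pinacol boronate F4. Used in excess in step 12 under ligand control, F4 gives 19 together with its C2 epimer F5; these are diastereomers and are separated by chromatography. The route is rejoined at 19.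

**Step 16.** Ionisation at benzylic C2 before displacement would cost stereospecificity and favour the 2,3-trans ring. Activation of the C3 hydroxyl instead would lead to five-ring closure. The fallback sets out from 23. Triethyl orthoformate and pyridinium p-toluenesulfonate convert the 2,3-diol into the cyclic ethyl orthoformate F6. On warming, F6 ionises to the dioxolanylium ion, which the phenol opens at C2 with inversion to give the 3-O-formate F7. KHCO3 in methanol removes the formate and gives 24.

**Step 6.** The 3-O-acyl group slows ionisation at C4 and can trap the cation as an orthoester, and attack through C6 of 7 would give the 4→6 isomer. The fallback sets out from 2 and installs the ester after the coupling, which also moves the DDQ oxidation away from the deactivating ester. NBS gives 8-bromo-penta-O-benzyl-epigallocatechin F8. DDQ and 2-ethoxyethanol give its 4β-(2-ethoxyethoxy) ether F9. TMSOTf-promoted coupling with 7 gives the dimer alcohol F10. Esterification with acid 3 (DCC, DMAP) gives 8.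

## Further compounds

F1 | step 12 | 4β-(2-ethoxyethoxy)-octa-O-benzyl-epigallocatechin gallate (no bromine) | O=C(O[C@@H]1[C@@H](OCCOCC)c2c(OCc9ccccc9)cc(OCc9ccccc9)cc2O[C@@H]1c7cc(OCc9ccccc9)c(OCc9ccccc9)c(OCc9ccccc9)c7)c7cc(OCc9ccccc9)c(OCc9ccccc9)c(OCc9ccccc9)c7

F2 | step 12 | tetradeca-O-benzyl epigallocatechin 3-O-gallate-(4β→8)-epigallocatechin (C8–H in the gallate-bearing unit) | O=C(O[C@@H]1[C@@H](c2c(OCc9ccccc9)cc(OCc9ccccc9)c3c2O[C@H](c7cc(OCc9ccccc9)c(OCc9ccccc9)c(OCc9ccccc9)c7)[C@H](OCc9ccccc9)C3)c2c(OCc9ccccc9)cc(OCc9ccccc9)cc2O[C@@H]1c7cc(OCc9ccccc9)c(OCc9ccccc9)c(OCc9ccccc9)c7)c7cc(OCc9ccccc9)c(OCc9ccccc9)c(OCc9ccccc9)c7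

F3 | step 12 | 4β-(2-ethoxyethoxy)-5,7,3′,4′,5′-penta-O-benzyl-epigallocatechin (3-OH free) | O[C@@H]1[C@@H](OCCOCC)c2c(OCc9ccccc9)cc(OCc9ccccc9)cc2O[C@@H]1c7cc(OCc9ccccc9)c(OCc9ccccc9)c(OCc9ccccc9)c7

F4 | step 8 | racemic (tert-butyldimethylsilyloxy)[3,4,5-tris(benzyloxy)phenyl]methyl pinacol boronate | CC1(C)OB(OC1(C)C)C(O[Si](C)(C)C(C)(C)C)c7cc(OCc9ccccc9)c(OCc9ccccc9)c(OCc9ccccc9)c7

F5 | step 8 | C2 epimer of 19 (side chain 1R,2R,3S) | O=C(O[C@@H]1[C@@H](c2c(OCc9ccccc9)cc(OCc9ccccc9)c3c2O[C@H](c7cc(OCc9ccccc9)c(OCc9ccccc9)c(OCc9ccccc9)c7)[C@H](OCc9ccccc9)C3)c2c(OCc9ccccc9)cc(OCc9ccccc9)c([C@@H](c4c(OCc9ccccc9)cc(OCc9ccccc9)cc4OCOC)[C@@H](B5OC(C)(C)C(C)(C)O5)[C@H](O[Si](C)(C)C(C)(C)C)c7cc(OCc9ccccc9)c(OCc9ccccc9)c(OCc9ccccc9)c7)c2O[C@@H]1c7cc(OCc9ccccc9)c(OCc9ccccc9)c(OCc9ccccc9)c7)c7cc(OCc9ccccc9)c(OCc9ccccc9)c(OCc9ccccc9)c7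

F6 | step 16 | cyclic ethyl orthoformate of the 2,3-diol of 23 (2-ethoxy-1,3-dioxolane, mixture at the orthoester carbon) | O=C(O[C@@H]1[C@@H](c2c(OCc9ccccc9)cc(OCc9ccccc9)c3c2O[C@H](c7cc(OCc9ccccc9)c(OCc9ccccc9)c(OCc9ccccc9)c7)[C@H](OCc9ccccc9)C3)c2c(OCc9ccccc9)cc(OCc9ccccc9)c([C@@H](c4c(OCc9ccccc9)cc(OCc9ccccc9)cc4O)[C@H]5OC(OCC)O[C@H]5c7cc(OCc9ccccc9)c(OCc9ccccc9)c(OCc9ccccc9)c7)c2O[C@@H]1c7cc(OCc9ccccc9)c(OCc9ccccc9)c(OCc9ccccc9)c7)c7cc(OCc9ccccc9)c(OCc9ccccc9)c(OCc9ccccc9)c7

F7 | step 16 | 3-O-formate of 24 (upper unit) | O=C(O[C@@H]1[C@@H](c2c(OCc9ccccc9)cc(OCc9ccccc9)c3c2O[C@H](c7cc(OCc9ccccc9)c(OCc9ccccc9)c(OCc9ccccc9)c7)[C@H](OCc9ccccc9)C3)c2c(OCc9ccccc9)cc(OCc9ccccc9)c([C@H]3c4c(OCc9ccccc9)cc(OCc9ccccc9)cc4O[C@H](c7cc(OCc9ccccc9)c(OCc9ccccc9)c(OCc9ccccc9)c7)[C@@H]3OC=O)c2O[C@@H]1c7cc(OCc9ccccc9)c(OCc9ccccc9)c(OCc9ccccc9)c7)c7cc(OCc9ccccc9)c(OCc9ccccc9)c(OCc9ccccc9)c7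

F8 | step 6 | 8-bromo-5,7,3′,4′,5′-penta-O-benzyl-epigallocatechin | O[C@@H]1Cc2c(OCc9ccccc9)cc(OCc9ccccc9)c(Br)c2O[C@@H]1c7cc(OCc9ccccc9)c(OCc9ccccc9)c(OCc9ccccc9)c7

F9 | step 6 | 8-bromo-4β-(2-ethoxyethoxy)-5,7,3′,4′,5′-penta-O-benzyl-epigallocatechin | O[C@@H]1[C@@H](OCCOCC)c2c(OCc9ccccc9)cc(OCc9ccccc9)c(Br)c2O[C@@H]1c7cc(OCc9ccccc9)c(OCc9ccccc9)c(OCc9ccccc9)c7

F10 | step 6 | undeca-O-benzyl 8-bromo-epigallocatechin-(4β→8)-epigallocatechin with free 3-OH in the brominated unit | O[C@@H]1[C@@H](c2c(OCc9ccccc9)cc(OCc9ccccc9)c3c2O[C@H](c7cc(OCc9ccccc9)c(OCc9ccccc9)c(OCc9ccccc9)c7)[C@H](OCc9ccccc9)C3)c2c(OCc9ccccc9)cc(OCc9ccccc9)c(Br)c2O[C@@H]1c7cc(OCc9ccccc9)c(OCc9ccccc9)c(OCc9ccccc9)c7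

A1 | alternative 1 | 3-O-TBS benzylated middle unit bearing at C4 a 4,6-bis(benzyloxy)-3-(2-oxoethyl)-2-[3,4,5-tris(benzyloxy)benzoyloxy]phenyl group | CC(C)(C)[Si](C)(C)O[C@@H]1[C@@H](c2c(OCc9ccccc9)cc(OCc9ccccc9)c(CC=O)c2OC(=O)c7cc(OCc9ccccc9)c(OCc9ccccc9)c(OCc9ccccc9)c7)c2c(OCc9ccccc9)cc(OCc9ccccc9)cc2O[C@@H]1c7cc(OCc9ccccc9)c(OCc9ccccc9)c(OCc9ccccc9)c7

A2 | alternative 1 | 3-O-TBS benzylated middle unit bonded at C4 to C8 of a 2-aryl-4H-chromene terminal unit | CC(C)(C)[Si](C)(C)O[C@@H]1[C@@H](c2c(OCc9ccccc9)cc(OCc9ccccc9)c3c2OC(c7cc(OCc9ccccc9)c(OCc9ccccc9)c(OCc9ccccc9)c7)=CC3)c2c(OCc9ccccc9)cc(OCc9ccccc9)cc2O[C@@H]1c7cc(OCc9ccccc9)c(OCc9ccccc9)c(OCc9ccccc9)c7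

A3 | alternative 2 | 3-benzyloxycyclobut-2-enone carrying at C4 the open middle-unit chain (terminal unit, galloyloxy, triethylsilyloxy; epimers at the ring carbon) | O=C(c7cc(OCc9ccccc9)c(OCc9ccccc9)c(OCc9ccccc9)c7)O[C@H]([C@@H](c2c(OCc9ccccc9)cc(OCc9ccccc9)c3c2O[C@H](c7cc(OCc9ccccc9)c(OCc9ccccc9)c(OCc9ccccc9)c7)[C@H](OCc9ccccc9)C3)C1C(=O)C=C1OCc9ccccc9)[C@@H](O[Si](CC)(CC)CC)c7cc(OCc9ccccc9)c(OCc9ccccc9)c(OCc9ccccc9)c7

A4 | alternative 2 | hexa-O-benzyl upper unit bearing a (triisopropylsilyloxy)ethynyl group at C4 (β) | CC(C)[Si](C(C)C)(C(C)C)OC#C[C@H]3c4c(OCc9ccccc9)cc(OCc9ccccc9)cc4O[C@H](c7cc(OCc9ccccc9)c(OCc9ccccc9)c(OCc9ccccc9)c7)[C@@H]3OCc9ccccc9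

A5 | alternative 2 | protected trimer with ring C of the middle unit open at O1–C2 (free C8a phenol, C7 triisopropylsilyl ether, C2 triethylsilyl ether) | O=C(c7cc(OCc9ccccc9)c(OCc9ccccc9)c(OCc9ccccc9)c7)O[C@H]([C@@H](c2c(OCc9ccccc9)cc(OCc9ccccc9)c3c2O[C@H](c7cc(OCc9ccccc9)c(OCc9ccccc9)c(OCc9ccccc9)c7)[C@H](OCc9ccccc9)C3)c2c(OCc9ccccc9)cc(O[Si](C(C)C)(C(C)C)C(C)C)c([C@H]3c4c(OCc9ccccc9)cc(OCc9ccccc9)cc4O[C@H](c7cc(OCc9ccccc9)c(OCc9ccccc9)c(OCc9ccccc9)c7)[C@@H]3OCc9ccccc9)c2O)[C@@H](O[Si](CC)(CC)CC)c7cc(OCc9ccccc9)c(OCc9ccccc9)c(OCc9ccccc9)c7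

A6 | alternative 3 | 3,5-bis(benzyloxy)-2-[1-(benzylated terminal unit C8)prop-2-enyl]phenyl 3,4,5-tris(benzyloxy)benzoate | C=C[C@@H](c2c(OCc9ccccc9)cc(OCc9ccccc9)c3c2O[C@H](c7cc(OCc9ccccc9)c(OCc9ccccc9)c(OCc9ccccc9)c7)[C@H](OCc9ccccc9)C3)c2c(OCc9ccccc9)cc(OCc9ccccc9)cc2OC(=O)c7cc(OCc9ccccc9)c(OCc9ccccc9)c(OCc9ccccc9)c7

A7 | alternative 3 | 2-aryl-4H-chromene form of the middle unit bonded at C4 to C8 of the benzylated terminal unit | C1(c7cc(OCc9ccccc9)c(OCc9ccccc9)c(OCc9ccccc9)c7)=C[C@@H](c2c(OCc9ccccc9)cc(OCc9ccccc9)c3c2O[C@H](c7cc(OCc9ccccc9)c(OCc9ccccc9)c(OCc9ccccc9)c7)[C@H](OCc9ccccc9)C3)c2c(OCc9ccccc9)cc(OCc9ccccc9)cc2O1
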